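Assumption (remark on the chemistry): the target is taken exactly as its SMILES defines it, with an unsubstituted phenyl group on C7 and no stereogenic element (slow rotation about the crowded C3–C7 and C4–aryl bonds is not treated as isomerism); the structures of the key step balance atom for atom and are used unchanged, and the preparation of the Grignard reagent is counted as a step.

Structural features

Ring A is a benzene ring with four different groups on four neighbouring carbons: methyl on C1, a (4-hydroxyphenyl)ethynyl group on C2, the exocyclic carbon C7 on C3 and a 4-hydroxyphenyl ring on C4; C5 and C6 are CH. C7 is the central carbon of a para-quinone methide: it is doubly bonded to C4 of a cyclohexa-2,5-dienone and singly bonded to a phenyl ring and to C3. The target has no stereocentre and, because the dienone is symmetric, no double-bond isomerism. The only stereocentre on the route is C7 at the carbinol stage; it has no stereogenic neighbour, is formed racemic and vanishes when C7 becomes trigonal. The fragile groups are the quinone methide (electrophilic at C7), the two free phenols, and the electron-rich diarylalkyne, which sits ortho to a carbon that ionises easily. The C4 aryl ring also lies within reach of a C7 cation, so a five-membered Friedel–Crafts closure to a fluorene is a latent side reaction. The real difficulty is the crowding and the positional order around C3: the C3–C7 bond must be made between two ortho substituents, and four groups must be placed on ring A without ambiguity. The key step uses the fact that the C4–aryl and C3–C7 bonds are vicinal and lie next to the C2 alkynyl group. A C3≡C4 aryne takes a nucleophile at C4 and an electrophile at C3, and the σ-withdrawing, rod-shaped alkynyl group controls both where the aryne is generated and which end is attacked.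

Logic of the disconnections

16 ⇒ 14. The C7=C bond of the quinone methide is traced back to a C7–OH bond, and the three phenolic O–H bonds to O–CH2OMe bonds. The reason is that the quinone methide would not survive any organometallic step, whereas the triaryl carbinol has the same oxidation level and ionises to it. C7 thereby becomes an sp3 carbon that can come from a ketone and an aryl nucleophile. The forward step must cleave three acetals and ionise C7–OH under acid mild enough that the cation neither closes onto the C4 aryl ring nor provokes hydration of the alkyne.

14 ⇒ 9 + 10 + 4. The C4–aryl bond and the C3–C7 bond are cut together. Both lie on adjacent carbons beside the alkynyl group, so they can be made in one flask through aryne 12: the aryl group of 10 enters as the nucleophile, and the carbonyl carbon of 4 as the electrophile for the arylmagnesium 13 left at C3. A 40-carbon carbinol is thus reduced to pieces of 17, 8 and 15 carbons. The forward step demands metalation of 9 at C3 and not at C5, addition to the aryne at C4, and addition of a doubly ortho-substituted arylmagnesium to a diaryl ketone. The fluorine is kept at C4 of 9: only there is the proton to be removed flanked by both the fluorine and the sp carbon, which brings it within reach of a hindered lithium amide. With the fluorine on C3 the single ortho hydrogen would be no more acidic than in fluorobenzene, and the alkyllithium bases then required would endanger the alkyne and the benzylic methyl group.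

9 ⇒ 7 + 2. The bond between the alkyne and the oxygenated ring is cut, together with the C–Si bond of 7 (through 8). An unsymmetrical diarylalkyne is best made from a terminal alkyne and an aryl iodide, and placing the silyl alkyne on the fluorinated ring lets 2 serve twice in the route. The forward step requires that 8, released in the flask, is cross-coupled faster than it dimerises, and that the C–F bond stays intact.

7 ⇒ 5 + 6. The bond from C2 of ring A to the alkyne is cut. Both partners are commercial, and the silyl cap guarantees a single coupling. The forward step must couple at the iodide next to the ortho methyl group and leave the fluoride untouched.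

10 ⇒ 2. The C–Mg bond is traced to the C–I bond. The forward step needs clean insertion of magnesium without homocoupling and an acetal that tolerates the reagent.

2 ⇒ 1 and 4 ⇒ 3. The O–CH2 bonds are cut. The free phenols would quench 10, 11 and 13 and would deactivate the ketone as a phenoxide. The methoxymethyl acetal is chosen because it survives bases, palladium, copper and fluoride and leaves in the final step under the same acid that ionises C7–OH. Methyl ethers would save both protections but would need BBr3-type cleavage in the presence of the alkyne and the C7 cation. The forward steps place no special demand.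

Other disconnections considered

Alternative 1: Ring A is opened at C3–C4 and C1–C6. C4–C5–C6 with the C4 aryl group is the enal (2E)-3-(4-methoxyphenyl)prop-2-enal A2; C1–C2–C3 with the methyl group and C7 (as a benzoyl carbon) is 1-phenylpentane-1,3-dione A3. Forward, a secondary amine would activate A2 as an iminium ion and the central carbon of A3 would add to it (C3–C4). The α-carbon of the ethyl ketone would then condense with the aldehyde (C1–C6), and iodine in DMSO would dehydrogenate the cyclohexenone to the phenol [2-hydroxy-6-(4-methoxyphenyl)-3-methylphenyl](phenyl)methanone A1.
- In its favour: the substitution pattern of ring A is written into two acyclic partners, so no positional selectivity on an aromatic ring is needed. On this point it is better than the chosen plan. The ring-forming step needs no cryogenic organometallic reagent, which is also better operationally.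
- Against it here: C2 arrives as a hydroxyl group and C7 as a ketone. Reaching 16 therefore needs triflation, a Sonogashira coupling at a position flanked by the methyl and benzoyl groups, addition of an oxygenated aryl nucleophile to a ketone between two ortho substituents, and O-deprotection. The methyl ether drawn in A1 would call for a strong Lewis acid at the end, with the alkyne and the C7 cation present. In the annulation, O-cyclisation of the diketone adduct to a pyran-type hemiacetal can compete with the C-aldol closure.
- Comparison: on structure, both plans end with a C7 carbinol that is ionised, but the chosen plan sets C7 with all three rings in the ring A-functionalising step itself. On mechanism, enamine and iminium chemistry is the more predictable, while the late couplings at the crowded C2 and C7 carry the risk instead. On step economy, about six linear steps compare with a longest linear sequence of four, while the total number of operations is about equal.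

Alternative 2: Ring A is opened at C1–C2 and C3–C4. The diene 1-(methoxymethoxy)-4-[(1E,3E)-penta-1,3-dien-1-yl]benzene A5 supplies C1 (with the methyl group), C6, C5 and C4 (with the aryl group). The diynone 1,5-bis[4-(methoxymethoxy)phenyl]penta-2,4-diyn-1-one A6 supplies C2 (with the arylethynyl group) and C3 (with C7 as an aroyl carbon). Forward, a thermal [4+2] cycloaddition at the aroyl-activated triple bond, followed by DDQ in the same flask, would give the ketone [4-(methoxymethoxy)phenyl]{6-[4-(methoxymethoxy)phenyl]-2-{[4-(methoxymethoxy)phenyl]ethynyl}-3-methylphenyl}methanone A4. Addition of a phenyl nucleophile to A4 would then give 14.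
- In its favour: the benzene ring and all four substituents appear in one operation, with the alkyne already in place. No strong base is involved, and no question of C–H acidity arises, which is better than the chosen plan on this point. The protecting groups and the final step are the same, which is equal.
- Against it here: the orientation depends on the aryl terminus of A5 outweighing the methyl terminus. The two triple bonds of A6 must be differentiated, and conjugated diynones are thermally labile. A5 and A6 each need several steps. A4 is still a ketone, so a further addition to a hindered carbonyl group is needed before the route reaches 14.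
- Comparison: on structure, the two plans meet at 14. On mechanism, a concerted cycloaddition is robust, but its regiochemistry is less firmly secured than the aryne addition, which is governed by the alkynyl group. On step economy, the chosen plan is clearly shorter.

Alternative 3: Ring A is opened at C1–C6 and C4–C5. The pyrone ethyl 2-(4-methoxyphenyl)-4-[(4-methoxyphenyl)ethynyl]-5-methyl-6-oxo-6H-pyran-3-carboxylate A8 supplies C1 to C4 with all four substituents (C7 as the ester carbon), and butyl vinyl ether A9 supplies C5 and C6. Forward, an inverse-demand [4+2] cycloaddition across the pyrone termini, loss of CO2 and elimination of butanol would give ethyl 6-(4-methoxyphenyl)-2-[(4-methoxyphenyl)ethynyl]-3-methylbenzoate A7.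
- In its favour: the orientation of A9 is irrelevant, since both of its carbons end as unsubstituted CH. This removes every regiochemical question and is better than the chosen plan on this point. The by-products are volatile.
- Against it here: C7 of 16 carries two different rings, so the ester of A7 must take two different aryl nucleophiles in succession through a hindered ketone. An ester suits targets with two identical rings on C7 far better. A8 is a fully substituted pyrone with substituents on both diene termini, so the cycloaddition should be slow, and A8 itself requires a multistep synthesis. The methyl ethers again impose a harsh final deprotection.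
- Comparison: on structure, C7 arrives at the wrong oxidation level for an unsymmetrical triarylmethane. On mechanism, the pericyclic cascade is the equal of the aryne relay in predictability. On step economy, it is distinctly longer.

Key step: step 6

Step 1
Reactants: 1 4-iodophenol
Product: 2 1-iodo-4-(methoxymethoxy)benzene
Conditions: MOMCl, i-Pr2NEt, CH2Cl2, 0 °C → rt
Reagents that add atoms: chloromethyl methyl ether, COCCl
Why: O-alkylation of the phenol with the highly electrophilic α-chloro ether (Williamson-type acetal formation); the MOM ether tolerates palladium, copper, fluoride and organomagnesium reagents and is removed by the acid used in step 7.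

Step 2
Reactants: 3 (4-hydroxyphenyl)(phenyl)methanone
Product: 4 [4-(methoxymethoxy)phenyl](phenyl)methanone
Conditions: MOMCl, i-Pr2NEt, CH2Cl2, 0 °C → rt
Reagents that add atoms: chloromethyl methyl ether, COCCl
Why: The same O-alkylation; the carbonyl group is untouched, and capping the phenol prevents protonation of the arylmagnesium and formation of an unreactive phenoxide-conjugated ketone in step 6.

Step 3
Reactants: 5 4-fluoro-2-iodo-1-methylbenzene; 6 ethynyltrimethylsilane
Product: 7 [(5-fluoro-2-methylphenyl)ethynyl]trimethylsilane
Conditions: PdCl2(PPh3)2 (cat.), CuI (cat.), Et3N, THF, rt → 45 °C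
Reagents that add atoms: none
Why: Sonogashira coupling; the C–I bond adds to zerovalent palladium under mild conditions despite the ortho methyl group, the C–F bond is inert, and the silyl cap allows only one coupling.

Step 4
Reactants: 7 [(5-fluoro-2-methylphenyl)ethynyl]trimethylsilane; 2 1-iodo-4-(methoxymethoxy)benzene
Product: 9 4-fluoro-2-{[4-(methoxymethoxy)phenyl]ethynyl}-1-methylbenzene, via 2-ethynyl-4-fluoro-1-methylbenzene 8 (not isolated)
Conditions: PdCl2(PPh3)2 (cat.), CuI (cat.), Bu4NF, Et3N, THF (degassed), rt → 45 °C
Reagents that add atoms: none
Why: Fluoride cleaves the C(sp)–Si bond and releases 8 in the flask, where it is coupled with the aryl iodide 2 (in situ desilylation followed by Sonogashira coupling, a known one-flask variant); the C–F bond and the MOM acetal are inert, and the volatile alkyne 8 need not be handled.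

Step 5
Reactants: 2 1-iodo-4-(methoxymethoxy)benzene
Product: 10 [4-(methoxymethoxy)phenyl]magnesium iodide (titrated THF solution, used directly)
Conditions: Mg turnings (I2-activated), THF, rt → 45 °C
Reagents that add atoms: magnesium, [Mg]
Why: Insertion of magnesium into the C–I bond (Grignard formation) is fast for aryl iodides, and the MOM acetal offers no acidic or electrophilic site; the same iodide 2 thus supplies both the alkyne terminus and the C4 aryl nucleophile.

Step 6
Reactants: 9 4-fluoro-2-{[4-(methoxymethoxy)phenyl]ethynyl}-1-methylbenzene; 10 [4-(methoxymethoxy)phenyl]magnesium iodide; 4 [4-(methoxymethoxy)phenyl](phenyl)methanone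
Product: 14 racemic [4-(methoxymethoxy)phenyl]{6-[4-(methoxymethoxy)phenyl]-2-{[4-(methoxymethoxy)phenyl]ethynyl}-3-methylphenyl}(phenyl)methanol, via C3-lithiated fluoroarene 11 (not isolated), via C3≡C4 aryne 12 (not isolated), via C3 arylmagnesium iodide 13 (not isolated)
Conditions: lithium 2,2,6,6-tetramethylpiperidide (from 2,2,6,6-tetramethylpiperidine, n-BuLi), THF, −78 °C; then 10, −78 °C → rt; then 4 (excess), 0 → 40 °C; aq NH4Cl
Reagents that add atoms: none
Why: The hindered amide, too bulky to add to an aryne or to the alkyne, removes H–C3 of 9 (ortho-lithiation) to give 11; this proton is flanked by fluorine and by the sp carbon and is therefore the most acidic on the molecule, whereas C5–H has only the fluorine beside it, and since amide metalation is reversible the doubly activated site should prevail. On warming in the presence of 10, fluoride leaves and aryne 12 forms between C3 and C4; the closest known reaction type is the aryne route to ortho-functionalised biaryls, in which an aryl Grignard reagent adds to an aryne made from an ortho-metalated haloarene and the resulting 2-biarylmagnesium is trapped by an electrophile. The aryl group of 10 adds to C4 to give 13, because the σ-withdrawing alkynyl group at C2 distorts the aryne so that C4 is the more electrophilic terminus and the carbanion develops at C3 beside the sp carbon, and because C4 is also the less hindered end. Arylmagnesium 13 then adds to the carbonyl group of 4 (Grignard 1,2-addition; 4 has no α-hydrogen, so enolisation cannot compete), which forms the C3–C7 bond, and aqueous NH4Cl releases 14. No ring is closed. The new stereocentre at C7 is formed without any controlling element, both faces of the ketone being attacked alike, so 14 is racemic; this is immaterial because C7 becomes trigonal in step 7. The selectivities needed are the site of metalation (C3 over C5, the benzylic methyl group and the positions ortho to the MOM ethers) and the orientation of the aryne addition, and both are secured by the C2 alkynyl group together with the C4 fluorine. An excess of 4 is used because surplus 10 also consumes it, and the work-up is kept cold so that the magnesium alkoxide does not add to the neighbouring alkyne.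

Step 7
Reactants: 14 racemic [4-(methoxymethoxy)phenyl]{6-[4-(methoxymethoxy)phenyl]-2-{[4-(methoxymethoxy)phenyl]ethynyl}-3-methylphenyl}(phenyl)methanol
Product: 16 selaginellin A (4-[{4'-hydroxy-3-[(4-hydroxyphenyl)ethynyl]-4-methyl[1,1'-biphenyl]-2-yl}(phenyl)methylidene]cyclohexa-2,5-dien-1-one), via triphenol carbinol 15 (not isolated)
Conditions: HCl (aq), MeOH/THF, rt → 45 °C
Reagents that add atoms: none
Why: Acid-catalysed acetal exchange with methanol removes the three MOM groups as dimethoxymethane to give 15, and the tertiary, triply benzylic C7–OH ionises (SN1); the cation is the O-protonated quinone methide, so loss of the phenolic proton gives 16 (dehydration of a 4-hydroxytrityl alcohol to a fuchsone). Capture of the cation by methanol is reversible and leads to the same product on work-up, and the racemic centre of 14 disappears.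

Compound list

1 | 4-iodophenol | Oc1ccc(I)cc1 | starting material
2 | 1-iodo-4-(methoxymethoxy)benzene | COCOc1ccc(I)cc1 | intermediate
3 | (4-hydroxyphenyl)(phenyl)methanone | O=C(c1ccccc1)c1ccc(O)cc1 | starting material
4 | [4-(methoxymethoxy)phenyl](phenyl)methanone | O=C(c1ccccc1)c1ccc(OCOC)cc1 | intermediate
5 | 4-fluoro-2-iodo-1-methylbenzene | Cc1ccc(F)cc1I | starting material
6 | ethynyltrimethylsilane | C#C[Si](C)(C)C | starting material
7 | [(5-fluoro-2-methylphenyl)ethynyl]trimethylsilane | Cc1ccc(F)cc1C#C[Si](C)(C)C | intermediate
8 | 2-ethynyl-4-fluoro-1-methylbenzene | Cc1ccc(F)cc1C#C | intermediate (not isolated)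
9 | 4-fluoro-2-{[4-(methoxymethoxy)phenyl]ethynyl}-1-methylbenzene | Cc1ccc(F)cc1C#Cc1ccc(OCOC)cc1 | intermediate
10 | [4-(methoxymethoxy)phenyl]magnesium iodide | COCOc1ccc([Mg]I)cc1 | intermediate
11 | (6-fluoro-2-{[4-(methoxymethoxy)phenyl]ethynyl}-3-methylphenyl)lithium | Cc1ccc(F)c([Li])c1C#Cc1ccc(OCOC)cc1 | intermediate (not isolated)
12 | 3-{[4-(methoxymethoxy)phenyl]ethynyl}-4-methyl-1,2-didehydrobenzene | CC1=C(C#Cc2ccc(OCOC)cc2)C#CC=C1 | intermediate (not isolated)
13 | {6-[4-(methoxymethoxy)phenyl]-2-{[4-(methoxymethoxy)phenyl]ethynyl}-3-methylphenyl}magnesium iodide | Cc1ccc(-c2ccc(OCOC)cc2)c([Mg]I)c1C#Cc1ccc(OCOC)cc1 | intermediate (not isolated)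
14 | racemic [4-(methoxymethoxy)phenyl]{6-[4-(methoxymethoxy)phenyl]-2-{[4-(methoxymethoxy)phenyl]ethynyl}-3-methylphenyl}(phenyl)methanol | Cc1ccc(-c2ccc(OCOC)cc2)c(C(O)(c2ccccc2)c2ccc(OCOC)cc2)c1C#Cc1ccc(OCOC)cc1 | intermediate
15 | racemic 2-[hydroxy(4-hydroxyphenyl)(phenyl)methyl]-3-[(4-hydroxyphenyl)ethynyl]-4-methyl-[1,1'-biphenyl]-4'-ol | Cc1ccc(-c2ccc(O)cc2)c(C(O)(c2ccccc2)c2ccc(O)cc2)c1C#Cc1ccc(O)cc1 | intermediate (not isolated)
16 | selaginellin A, 4-[{4'-hydroxy-3-[(4-hydroxyphenyl)ethynyl]-4-methyl[1,1'-biphenyl]-2-yl}(phenyl)methylidene]cyclohexa-2,5-dien-1-one | Cc1ccc(-c2ccc(O)cc2)c(C(=C2C=CC(=O)C=C2)c2ccccc2)c1C#Cc1ccc(O)cc1 | target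

Total step count: 7 (steps 1 to 7, the preparation of the Grignard reagent included).
Longest linear sequence: 4 steps (5 → 7 → 9 → 14 → 16 through steps 3, 4, 6 and 7; the branches from 1 through steps 1, 4, 6, 7 or 1, 5, 6, 7 are equally long).

Steps least certain to work

Step 6 (key step). The most likely failure is in the last event of the relay. Addition of the doubly ortho-substituted arylmagnesium 13 to the diaryl ketone 4 is sterically slow, so electron transfer to the ketone or slow protonation of 13 by the liberated amine can compete while surplus 10 consumes 4. A smaller concern is partial metalation at C5, which would show up as isomeric biaryls. The fallback sets out from 13, generated from 9 and 10 exactly as in step 6, and returns at 14. Arylmagnesium 13 is captured with benzaldehyde, which is far more electrophilic and less hindered than 4, to give racemic {6-[4-(methoxymethoxy)phenyl]-2-{[4-(methoxymethoxy)phenyl]ethynyl}-3-methylphenyl}(phenyl)methanol F1. Dess–Martin oxidation should convert this alcohol into {6-[4-(methoxymethoxy)phenyl]-2-{[4-(methoxymethoxy)phenyl]ethynyl}-3-methylphenyl}(phenyl)methanone F2. Addition of 10, premixed with anhydrous CeCl3 to favour 1,2-addition of an unhindered aryl nucleophile to the hindered carbonyl group, should then give 14.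

Step 7. The three aryl MOM ethers are lost one after another, and if this requires stronger acid or longer exposure, the C7 cation persists. It can then close onto the ortho position of the C4 aryl ring (Friedel–Crafts formation of a fluorene), or the electron-rich alkyne can be hydrated. The fallback sets out from 14 and returns at 16. Ionic hydrogenation (Et3SiH, CF3CO2H, CH2Cl2, 0 °C) should reduce the cation as fast as it forms and give racemic 4'-(methoxymethoxy)-2-{[4-(methoxymethoxy)phenyl](phenyl)methyl}-3-{[4-(methoxymethoxy)phenyl]ethynyl}-4-methyl-1,1'-biphenyl F3; partial loss of MOM groups at this stage is harmless. With no ionisable C7–O bond left, HCl in methanol can be applied for as long as needed and should give racemic 2-[(4-hydroxyphenyl)(phenyl)methyl]-3-[(4-hydroxyphenyl)ethynyl]-4-methyl-[1,1'-biphenyl]-4'-ol F4. Dehydrogenation of this 4-hydroxyphenyl-substituted triarylmethane with one equivalent of DDQ (the classical oxidation of 4-hydroxytriarylmethanes to fuchsones) should then give 16.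

Step 4. Fluoride releases the terminal alkyne 8 all at once, while oxidative addition of the electron-rich iodide 2 is comparatively slow, so copper-mediated oxidative dimerisation of the alkyne (Glaser coupling) can outrun the cross-coupling. The fallback sets out from 2, 6 and 5 and returns at 9. It moves the alkyne to the other ring and separates desilylation from coupling. Sonogashira coupling of 2 with 6 (PdCl2(PPh3)2, CuI, Et3N) should give trimethyl{[4-(methoxymethoxy)phenyl]ethynyl}silane F5. K2CO3 in methanol should release 1-ethynyl-4-(methoxymethoxy)benzene F6, which is isolated and added slowly to 5 under Sonogashira conditions to give 9.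

Further compounds

F1 | step 6 | racemic {6-[4-(methoxymethoxy)phenyl]-2-{[4-(methoxymethoxy)phenyl]ethynyl}-3-methylphenyl}(phenyl)methanol | Cc1ccc(-c2ccc(OCOC)cc2)c(C(O)c2ccccc2)c1C#Cc1ccc(OCOC)cc1
F2 | step 6 | {6-[4-(methoxymethoxy)phenyl]-2-{[4-(methoxymethoxy)phenyl]ethynyl}-3-methylphenyl}(phenyl)methanone | Cc1ccc(-c2ccc(OCOC)cc2)c(C(=O)c2ccccc2)c1C#Cc1ccc(OCOC)cc1
F3 | step 7 | racemic 4'-(methoxymethoxy)-2-{[4-(methoxymethoxy)phenyl](phenyl)methyl}-3-{[4-(methoxymethoxy)phenyl]ethynyl}-4-methyl-1,1'-biphenyl | Cc1ccc(-c2ccc(OCOC)cc2)c(C(c2ccccc2)c2ccc(OCOC)cc2)c1C#Cc1ccc(OCOC)cc1
F4 | step 7 | racemic 2-[(4-hydroxyphenyl)(phenyl)methyl]-3-[(4-hydroxyphenyl)ethynyl]-4-methyl-[1,1'-biphenyl]-4'-ol | Cc1ccc(-c2ccc(O)cc2)c(C(c2ccccc2)c2ccc(O)cc2)c1C#Cc1ccc(O)cc1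
F5 | step 4 | trimethyl{[4-(methoxymethoxy)phenyl]ethynyl}silane | COCOc1ccc(C#C[Si](C)(C)C)cc1
F6 | step 4 | 1-ethynyl-4-(methoxymethoxy)benzene | COCOc1ccc(C#C)cc1
A1 | alternative 1 | [2-hydroxy-6-(4-methoxyphenyl)-3-methylphenyl](phenyl)methanone | Cc1ccc(-c2ccc(OC)cc2)c(C(=O)c2ccccc2)c1O
A2 | alternative 1 | (2E)-3-(4-methoxyphenyl)prop-2-enal | COc1ccc(/C=C/C=O)cc1
A3 | alternative 1 | 1-phenylpentane-1,3-dione | CCC(=O)CC(=O)c1ccccc1
A4 | alternative 2 | [4-(methoxymethoxy)phenyl]{6-[4-(methoxymethoxy)phenyl]-2-{[4-(methoxymethoxy)phenyl]ethynyl}-3-methylphenyl}methanone | Cc1ccc(-c2ccc(OCOC)cc2)c(C(=O)c2ccc(OCOC)cc2)c1C#Cc1ccc(OCOC)cc1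
A5 | alternative 2 | 1-(methoxymethoxy)-4-[(1E,3E)-penta-1,3-dien-1-yl]benzene | C/C=C/C=C/c1ccc(OCOC)cc1
A6 | alternative 2 | 1,5-bis[4-(methoxymethoxy)phenyl]penta-2,4-diyn-1-one | O=C(C#CC#Cc1ccc(OCOC)cc1)c1ccc(OCOC)cc1
A7 | alternative 3 | ethyl 6-(4-methoxyphenyl)-2-[(4-methoxyphenyl)ethynyl]-3-methylbenzoate | CCOC(=O)c1c(-c2ccc(OC)cc2)ccc(C)c1C#Cc1ccc(OC)cc1
A8 | alternative 3 | ethyl 2-(4-methoxyphenyl)-4-[(4-methoxyphenyl)ethynyl]-5-methyl-6-oxo-6H-pyran-3-carboxylate | CCOC(=O)C1=C(c2ccc(OC)cc2)OC(=O)C(C)=C1C#Cc1ccc(OC)cc1
A9 | alternative 3 | butyl vinyl ether | CCCCOC=C
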